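## Structural features

The target (27) is a meta-depside made of two benzene rings and no other ring, joined by one aryl ester from the C1 carbonyl of ring A to O5' of ring B. It has no stereocentre, so no stereocentres stand next to each other and nothing has to be set or preserved. Ring A carries, in order, the ester carbonyl (C1), a hydroxyl (C2), a formyl group (C3), a methoxyl (C4), hydrogen (C5) and methyl (C6); ring B is fully substituted with carboxyl (C1'), hydroxyl (C2'), formyl (C3'), hydroxyl (C4'), the acylated oxygen (C5') and methyl (C6'). The fragile groups are the aryl ester (in the target it sits beside a free 4'-hydroxyl, so base invites acyl migration or cleavage), the two chelated formyl groups (oxidation, Dakin cleavage, over-reduction) and the salicylic acid of ring B (decarboxylation in acid or on heating). The real difficulty is regiochemical and steric: the ring A formyl group lies between two oxygens, so an electrophilic formylation would have to choose between C3 and C5, ring B needs an oxygen at C5' that orsellinic acid lacks, and the ester joins a 2,6-disubstituted acid to a 2,6-disubstituted phenol. The key step exploits the vicinal pair C2–OH/C3–CHO of ring A with the C4 methoxyl beside C3: a C2–C3 aryne, polarised by that methoxyl, takes the oxygen at C2 and the formyl carbon at C3 from one molecule of DMF.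

## Logic of the disconnections

27 ⇒ 26. The three benzyl–oxygen bonds (the C1' ester, O2' and O4') are cut last. Neutral hydrogenolysis is the one set of conditions under which the depside ester, both aldehydes and the salicylic acid are all safe. In 26 ring B has no acidic hydroxyl or carboxyl, so the fluoride step meets only the phenol it creates. The forward step must stop before a formyl group is reduced.

26 ⇒ 21 + 22. The C2–O and C3–C(formyl) bonds are cut together. Both groups then arrive in one operation in a fixed 1,2-relationship, and ring A of 21 needs only silicon and triflate on neighbouring carbons. This removes any electrophilic formylation of ring A with its C3/C5 ambiguity. The forward step demands that the oxygen of 22 goes to C2 and not to C3, and that the depside ester survives fluoride.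

21 ⇒ 11 + 19. The acyl C–O5' bond is cut because it divides the molecule into two rings of similar effort (four steps to 11, five to 19). The forward acylation joins two di-ortho-substituted partners. It must run without fluoride, which would release the aryne early, and without strong acid, which would protodesilylate C3.

11 ⇒ 10 ⇒ 8 (through 9). The allyl–O bond of the ester, the S–O bond of the triflate and, before that, the carbamoyl–O bond are cut. The carboxyl is kept as an ester while the phenol is freed and triflated: a free acid would compete for the triflating agent, and as an acid chloride it would cyclise onto the carbamate N–H. Allyl is chosen because zerovalent palladium removes it under neutral conditions that touch neither triflate nor aryl silane. An N,N-dialkyl carbamate would direct the same metalations, but its removal needs hot hydroxide or hydride, which the aryl silane and the carboxyl would not tolerate. The N-isopropyl carbamate leaves by E1cB elimination with an amine base at 40 °C. The demand is a one-pot decarbamoylation and triflation at a hindered, chelated phenoxide.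

8 ⇒ 2 (through 5). The C1–C(carboxyl) bond and the C3–Si bond are cut, and both are formed in one flask. The C–H between the two oxygens is the most acidic one, so silicon goes there first; it marks C3 as the future aryne carbon and blocks it. C1 is then the only position ortho to the carbamate that is still free, and the carboxyl carbon arrives from a chloroformate already as the protected ester. The forward sequence demands that the first electrophile is used without excess, so that it does not consume the second base. The second lithiation, at a C–H flanked by the carbamate and the methyl group, must stay at −78 °C to prevent anionic Fries migration. The methyl group is meta to the directing group, so lateral lithiation is not expected.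

2 ⇒ 1. The carbamoyl–O bond is cut. This leads back to commercial 1 and installs the directing group that is later removed under mild conditions.

19 ⇒ 17 (through 18). The C5'–O bond is cut; in the forward sense C–Br becomes C–B and then C–O. Bromine is a placeholder that survives formylation and benzylation, so O5' ends up as the only free hydroxyl of ring B. The demands are borylation of a di-ortho-substituted bromide and an oxidation that spares the aldehyde.

17 ⇒ 16 ⇒ 14. The two benzyl–O ether bonds and the C3'–C(formyl) bond are cut. With C5' occupied by bromine, C3' is the only free ring position, so the formylation has no regiochemical choice. Both neighbouring hydroxyls activate it. The Lewis acid must spare the benzyl ester.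

14 ⇒ 13 ⇒ 12. The C5'–Br bond and the benzyl–O bond of the ester are cut. C5' is para to the 2'-hydroxyl and ortho to the 4'-hydroxyl, which is the innately preferred site of a 2,4-dihydroxybenzoate. The benzyl ester suppresses decarboxylation and leaves with the ethers at the end. The demand is clean monobromination at C5' and not at C3'.

## Other disconnections considered

Alternative 1: The cut is the C1–C6 bond of ring A. In the forward step the ring B aryl triketo ester benzyl 2,4-bis(benzyloxy)-6-methyl-5-[(3,5,7-trioxooctanoyl)oxy]benzoate A1 would cyclise by intramolecular aldol attack of its C2 enolate on the C7 ketone, then dehydrate and enolise to the orsellinate depside A2.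
- In its favour: the route is biomimetic, and the aromatisation is strongly downhill with no regiochemical ambiguity in the ring closure. On that point it is better than the chosen plan, whose aryne step carries a regiochemical risk.
- Also in its favour: the depside C–O bond would be made on an unhindered acyclic acyl donor, which is easier than the hindered acylation of step 10. The two ring A hydroxyls of A2 are differentiated by chelation, so 4-O-methylation would be selective.
- Against it: in A1 the aryl ester is the best leaving group in the molecule. Lactonisation of the triketide to a pyranone would expel the ring B phenoxide, and Claisen-type C-acylation is a second competing closure.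
- Against it: A2 lacks the methyl ether and both formyl groups. Ring A formylation faces the C3/C5 choice. C3' of ring B lies between two benzyloxy groups with no free phenol beside it. If the ring B aldehyde were carried through instead, it would be an aldol acceptor for the triketide enolates.
- Comparison: on structure it leaves unsolved exactly the problem that the chosen plan solves by marking C3 with silicon. On mechanism both rest on known reaction types. On step economy it is equal at best up to A2 and longer once the methylation and two formylations are added.

Alternative 2: The cuts are the C1–C(=O) and C(=O)–O5' bonds. In the forward step the aryl iodide 2-(benzyloxy)-3-iodo-6-methoxy-4-methylbenzaldehyde A3, carbon monoxide A4 and phenol 19 would combine under Pd(OAc)2, Xantphos and Et3N to the tetrabenzyl depside A5.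
- In its favour: it is the most convergent plan. Both formyl groups are in place before the union, so nothing regiochemical is left for the late stage; on this point it is better than the chosen plan.
- Also in its favour: no hindered benzoic acid has to be made and activated. A3 should be reachable from 1 in three or four steps, so the step count is equal or slightly lower. The end game is the same hydrogenolysis with one more benzyl group.
- Against it: the ester would be tetra-ortho-substituted. Oxidative addition into an iodide flanked by benzyloxy and methyl, and above all attack of the hindered, weakly nucleophilic phenoxide of 19 on a crowded aroylpalladium species, are expected to be slow. Reduction, decarbonylation to a diaryl ether and base-mediated damage to the aldehydes could then compete.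
- Against it: making A3 only moves the regiochemical problem (substitution between the oxygens of 1 versus its other sites) to the iodination and formylation of 1.
- Comparison: the chosen plan spreads its risk over a classical acylation and the aryne step. The alternative puts it into one catalytic step whose precedent lies with far less hindered partners.

Alternative 3: The cuts are the C5–C6 and C1–C2 bonds of ring A. In the forward step the diene 1,3-dimethoxy-1-(trimethylsilyloxy)buta-1,3-diene A6 would add to the ring B aryl but-2-ynoate benzyl 2,4-bis(benzyloxy)-5-(but-2-ynoyloxy)-6-methylbenzoate A7. Loss of methanol and of the silyl group would give the 2-hydroxy-4-methoxy-6-methylbenzoate A8.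
- In its favour: the polarity of diene and ynoate fixes the regiochemistry of the [4+2] addition. The 2-hydroxyl and 4-methoxyl emerge already differentiated, which is better than any plan that must methylate selectively.
- Also in its favour: the ester is made on small but-2-ynoic acid, which is easier than step 10. No strong base or fluoride touches the depside.
- Against it: a β-methyl ynoate is a sluggish dienophile that needs heat, while A6 is sensitive to heat and moisture.
- Against it: A8 lacks both formyl groups. Ring A formylation ortho to the free hydroxyl is conceivable but competes with C5 and needs a Lewis acid next to benzyl ethers. C3' of ring B has no handle. A formyl group carried in A7 would be attacked by the silyl ketene acetal diene.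
- Comparison: the ring construction is about as long as steps 1–4 of the chosen plan, so it is equal on that part. The two late formylations make it longer overall and less controlled.

Key step: step 11

Remarks on the chemistry:
- The target has no stereogenic element. Ring A is numbered C1 (carbonyl-bearing) to C6 (methyl-bearing), and ring B C1' (carboxyl-bearing) to C6'.
- Compounds 21 and 26 map onto the target atom for atom.
- Design choices on the way to 21: an N-isopropyl carbamate is preferred to an N,N-dialkyl one, both ortho-metalations are run in one flask on the transiently N-silylated carbamate, the carboxyl is carried as an allyl ester through the triflation, and the acid chloride is formed under neutral, fluoride-free conditions.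

## Route

Step 1
Reactants: 1 3-methoxy-5-methylphenol
Product: 2 3-methoxy-5-methylphenyl N-isopropylcarbamate
Conditions: i-PrNCO, Et3N (cat.), CH2Cl2, rt
Reagents that add atoms: isopropyl isocyanate, CC(C)N=C=O
Why: Base-catalysed addition of the phenol to the isocyanate (carbamoylation); the secondary carbamate is a strong ortho-directing group once N-silylated and can later be removed by mild E1cB elimination.

Step 2
Reactants: 2 3-methoxy-5-methylphenyl N-isopropylcarbamate
Product: 8 allyl 2-[(isopropylcarbamoyl)oxy]-4-methoxy-6-methyl-3-(trimethylsilyl)benzoate, via N-silyl carbamate 3 (not isolated), via first aryllithium 4 (not isolated), via bis-silyl carbamate 5 (not isolated), via second aryllithium 6 (not isolated), via N-silyl allyl ester 7 (not isolated)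
Conditions: TMSOTf, TMEDA, Et2O, rt; n-BuLi (2.1 equiv), TMEDA, −78 °C; TMSCl (1.0 equiv), −78 → −40 °C; s-BuLi, −78 °C; ClCO2CH2CH=CH2, −78 °C → rt; aq. NH4Cl
Reagents that add atoms: chlorotrimethylsilane, C[Si](C)(C)Cl; allyl chloroformate, C=CCOC(=O)Cl; trimethylsilyl trifluoromethanesulfonate, C[Si](C)(C)OS(=O)(=O)C(F)(F)F (the N-silyl group of 3 to 7, lost again on work-up)
Why: One-pot iterative directed ortho-metalation: transient N-silylation masks the N–H (the second equivalent of n-BuLi neutralises the TMEDA·HOTf formed), the C–H between the carbamate oxygen and the methoxyl is removed first by cooperative direction and silylated, and the silyl group then blocks that site so that s-BuLi lithiates the only remaining position ortho to the carbamate, the meta methyl group staying untouched. Acylation of the second aryllithium by the chloroformate at −78 °C, before any anionic Fries shift, gives the hindered ester, which resists a second addition. The N–Si bond is hydrolysed on the mild aqueous work-up while the C–Si bond stays.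

Step 3
Reactants: 8 allyl 2-[(isopropylcarbamoyl)oxy]-4-methoxy-6-methyl-3-(trimethylsilyl)benzoate
Product: 10 allyl 4-methoxy-6-methyl-2-{[(trifluoromethyl)sulfonyl]oxy}-3-(trimethylsilyl)benzoate, via silyl phenol 9 (not isolated)
Conditions: Et2NH (1.1 equiv), DBU, MeCN, 40 °C; then PhNTf2, 40 °C
Reagents that add atoms: N-phenylbis(trifluoromethanesulfonimide), O=S(=O)(N(c1ccccc1)S(=O)(=O)C(F)(F)F)C(F)(F)F
Why: E1cB cleavage of the secondary carbamate (N–H deprotonation, loss of isopropyl isocyanate, trapped by Et2NH as a urea) frees the phenoxide, which is sulfonylated in the same flask; the conditions are free of fluoride, hydroxide and acid, so the aryl silane and the allyl ester are kept.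

Step 4
Reactants: 10 allyl 4-methoxy-6-methyl-2-{[(trifluoromethyl)sulfonyl]oxy}-3-(trimethylsilyl)benzoate
Product: 11 4-methoxy-6-methyl-2-{[(trifluoromethyl)sulfonyl]oxy}-3-(trimethylsilyl)benzoic acid
Conditions: Pd(PPh3)4 (cat.), morpholine, THF, rt; aq. citric acid
Reagents that add atoms: none
Why: Tsuji–Trost deallylation: zerovalent palladium ionises the allyl ester to a π-allyl complex that morpholine captures; oxidative addition into the di-ortho-substituted aryl triflate is far slower at room temperature with PPh3, and no fluoride or strong acid is involved.

Step 5
Reactants: 12 orsellinic acid (2,4-dihydroxy-6-methylbenzoic acid)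
Product: 13 benzyl 2,4-dihydroxy-6-methylbenzoate
Conditions: BnBr, KHCO3, DMF, 40 °C
Reagents that add atoms: benzyl bromide, BrCc1ccccc1
Why: Chemoselective SN2 alkylation of the carboxylate: hydrogencarbonate deprotonates the acid but not the phenols; the ester also stops decarboxylation in later steps.

Step 6
Reactants: 13 benzyl 2,4-dihydroxy-6-methylbenzoate
Product: 14 benzyl 3-bromo-4,6-dihydroxy-2-methylbenzoate
Conditions: NBS (1.0 equiv), MeCN, −20 → 0 °C
Reagents that add atoms: N-bromosuccinimide, O=C1CCC(=O)N1Br
Why: Electrophilic aromatic bromination at C5' of ring B, which is para to the 2'-hydroxyl and ortho to the 4'-hydroxyl and the methyl group, the preferred site of 2,4-dihydroxybenzoates; one equivalent at low temperature limits attack at C3' and dibromination.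

Step 7
Reactants: 14 benzyl 3-bromo-4,6-dihydroxy-2-methylbenzoate
Product: 16 benzyl 3-bromo-5-formyl-4,6-dihydroxy-2-methylbenzoate, via chloro(methoxy)methyl arene 15 (not isolated)
Conditions: Cl2CHOMe, TiCl4, CH2Cl2, −10 → 0 °C; then ice, aq. HCl
Reagents that add atoms: dichloromethyl methyl ether, COC(Cl)Cl; water, O
Why: Rieche formylation: the only free ring position lies between two titanium-bound phenoxides, so the chloro(methoxy)carbenium ion has no regiochemical choice; the α-chloro ether is hydrolysed to the aldehyde on work-up, and the low temperature spares the benzyl ester.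

Step 8
Reactants: 16 benzyl 3-bromo-5-formyl-4,6-dihydroxy-2-methylbenzoate
Product: 17 benzyl 4,6-bis(benzyloxy)-3-bromo-5-formyl-2-methylbenzoate
Conditions: BnBr, K2CO3, DMF, 50 °C
Reagents that add atoms: benzyl bromide, BrCc1ccccc1
Why: Williamson etherification of both chelated, acidic phenols, which need a dipolar solvent and gentle warming; the hindered benzyl ester, the aryl bromide and the non-enolisable aldehyde are inert.

Step 9
Reactants: 17 benzyl 4,6-bis(benzyloxy)-3-bromo-5-formyl-2-methylbenzoate
Product: 19 benzyl 2,4-bis(benzyloxy)-3-formyl-5-hydroxy-6-methylbenzoate, via pinacol boronate 18 (not isolated)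
Conditions: B2pin2, Pd(OAc)2, SPhos, KOAc, 1,4-dioxane, 90 °C; then 30% aq. H2O2, NaHCO3, THF, 0 °C → rt
Reagents that add atoms: hydrogen peroxide, OO (the phenol oxygen); bis(pinacolato)diboron, CC1(C)OB(OC1(C)C)B1OC(C)(C)C(C)(C)O1 (the boron of 18, lost again)
Why: Miyaura borylation with a bulky dialkylbiarylphosphine, chosen because the bromide is flanked by benzyloxy and methyl, then oxidation of the C–B bond by 1,2-aryl shift from boron to oxygen. Boronate oxidation should be much faster than Dakin-type attack on a non-phenolic aldehyde, and the new hydroxyl is meta to the formyl group.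

Step 10
Reactants: 11 4-methoxy-6-methyl-2-{[(trifluoromethyl)sulfonyl]oxy}-3-(trimethylsilyl)benzoic acid; 19 benzyl 2,4-bis(benzyloxy)-3-formyl-5-hydroxy-6-methylbenzoate
Product: 21 benzyl 2,4-bis(benzyloxy)-3-formyl-6-methyl-5-{[4-methoxy-6-methyl-2-(trifluoromethylsulfonyloxy)-3-(trimethylsilyl)benzoyl]oxy}benzoate, via acid chloride 20 (not isolated)
Conditions: 1-chloro-N,N,2-trimethylprop-1-en-1-amine, CH2Cl2, 0 °C → rt; then 19, Et3N, DMAP, CH2Cl2, rt → 40 °C
Reagents that add atoms: 1-chloro-N,N,2-trimethylprop-1-en-1-amine, CC(C)=C(Cl)N(C)C (the chlorine of 20, lost again)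
Why: The α-chloroenamine converts the acid into its chloride under neutral conditions (an amide is the only by-product, no HCl, no fluoride), which protects the aryl silane; DMAP-catalysed acylation of the phenol then forms the depside ester, the small acyl chloride being the most reliable electrophile for a di-ortho-substituted acid.

Step 11
Reactants: 21 benzyl 2,4-bis(benzyloxy)-3-formyl-6-methyl-5-{[4-methoxy-6-methyl-2-(trifluoromethylsulfonyloxy)-3-(trimethylsilyl)benzoyl]oxy}benzoate; 22 N,N-dimethylformamide
Product: 26 benzyl 2,4-bis(benzyloxy)-3-formyl-5-[(3-formyl-2-hydroxy-4-methoxy-6-methylbenzoyl)oxy]-6-methylbenzoate, via aryne 23 (not isolated), via benzoxete 24 (not isolated), via quinone methide aminal 25 (not isolated)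
Conditions: CsF, DMF (dry, solvent and reagent), rt; then H2O, aq. NH4Cl
Reagents that add atoms: N,N-dimethylformamide, CN(C)C=O; water, O
Why: Fluoride attacks silicon of 21 and the C3 carbanion expels the C2 triflate, giving aryne 23 (fluoride-induced 1,2-elimination of an ortho-silylaryl triflate). The carbonyl oxygen of 22 adds to C2 and the resulting C3 aryl anion closes onto the iminium carbon to give benzoxete 24, which opens by 4π electrocyclic ring opening to the ortho-quinone methide aminal 25; water hydrolyses 25 to the C2 phenol and the C3 aldehyde of 26 and releases dimethylamine. The closest known reaction type is the insertion of arynes from ortho-silylaryl triflates into the C=O bond of formamides, which gives salicylaldehydes on hydrolysis. No ring persists: the only ring closed is the transient four-membered oxete (formal [2+2] addition across C=O), and it is opened in the same flask. No stereocentre is formed in 26; the aminal carbon of 24 is racemic and is lost. The step needs regioselective addition across C2–C3: the C4 methoxyl, through the inductive effect of an oxygen bound directly to the ring, makes the distal carbon C2 the electrophilic terminus and places the developing negative charge on C3 beside it, while the C1 ester is bound through carbon, distorts the aryne far less and should be overridden. It also needs chemoselectivity: CsF dissolves only sparingly in DMF, so the aryne is released slowly into a large excess of 22 and should be taken up by solvent before it meets the phenoxide of 26 or 25. The hindered depside ester, the benzyl groups and the ring B aldehyde are expected to be inert to fluoride at room temperature.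

Step 12
Reactants: 26 benzyl 2,4-bis(benzyloxy)-3-formyl-5-[(3-formyl-2-hydroxy-4-methoxy-6-methylbenzoyl)oxy]-6-methylbenzoate
Product: 27 3-formyl-5-[(3-formyl-2-hydroxy-4-methoxy-6-methylbenzoyl)oxy]-2,4-dihydroxy-6-methylbenzoic acid
Conditions: H2 (1 atm), Pd/C, EtOAc, rt
Reagents that add atoms: none
Why: Hydrogenolysis of the benzyl ester and the two benzyl ethers; at atmospheric pressure in a neutral aprotic solvent the chelated aryl aldehydes and the aryl ester should be reduced far more slowly, and the reaction is stopped after uptake of three equivalents of hydrogen.

## Compound list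

1 | 3-methoxy-5-methylphenol | COc1cc(C)cc(O)c1 | starting material
2 | 3-methoxy-5-methylphenyl N-isopropylcarbamate | COc1cc(C)cc(OC(=O)NC(C)C)c1 | intermediate
3 | 3-methoxy-5-methylphenyl N-isopropyl-N-(trimethylsilyl)carbamate | COc1cc(C)cc(OC(=O)N(C(C)C)[Si](C)(C)C)c1 | intermediate (not isolated)
4 | [2-{[isopropyl(trimethylsilyl)carbamoyl]oxy}-6-methoxy-4-methylphenyl]lithium | COc1cc(C)cc(OC(=O)N(C(C)C)[Si](C)(C)C)c1[Li] | intermediate (not isolated)
5 | 3-methoxy-5-methyl-2-(trimethylsilyl)phenyl N-isopropyl-N-(trimethylsilyl)carbamate | COc1cc(C)cc(OC(=O)N(C(C)C)[Si](C)(C)C)c1[Si](C)(C)C | intermediate (not isolated)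
6 | [2-{[isopropyl(trimethylsilyl)carbamoyl]oxy}-4-methoxy-6-methyl-3-(trimethylsilyl)phenyl]lithium | COc1cc(C)c([Li])c(OC(=O)N(C(C)C)[Si](C)(C)C)c1[Si](C)(C)C | intermediate (not isolated)
7 | allyl 2-{[isopropyl(trimethylsilyl)carbamoyl]oxy}-4-methoxy-6-methyl-3-(trimethylsilyl)benzoate | COc1cc(C)c(C(=O)OCC=C)c(OC(=O)N(C(C)C)[Si](C)(C)C)c1[Si](C)(C)C | intermediate (not isolated)
8 | allyl 2-[(isopropylcarbamoyl)oxy]-4-methoxy-6-methyl-3-(trimethylsilyl)benzoate | COc1cc(C)c(C(=O)OCC=C)c(OC(=O)NC(C)C)c1[Si](C)(C)C | intermediate
9 | allyl 2-hydroxy-4-methoxy-6-methyl-3-(trimethylsilyl)benzoate | COc1cc(C)c(C(=O)OCC=C)c(O)c1[Si](C)(C)C | intermediate (not isolated)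
10 | allyl 4-methoxy-6-methyl-2-{[(trifluoromethyl)sulfonyl]oxy}-3-(trimethylsilyl)benzoate | COc1cc(C)c(C(=O)OCC=C)c(OS(=O)(=O)C(F)(F)F)c1[Si](C)(C)C | intermediate
11 | 4-methoxy-6-methyl-2-{[(trifluoromethyl)sulfonyl]oxy}-3-(trimethylsilyl)benzoic acid | COc1cc(C)c(C(=O)O)c(OS(=O)(=O)C(F)(F)F)c1[Si](C)(C)C | intermediate
12 | orsellinic acid (2,4-dihydroxy-6-methylbenzoic acid) | Cc1cc(O)cc(O)c1C(=O)O | starting material
13 | benzyl 2,4-dihydroxy-6-methylbenzoate | Cc1cc(O)cc(O)c1C(=O)OCc1ccccc1 | intermediate
14 | benzyl 3-bromo-4,6-dihydroxy-2-methylbenzoate | Cc1c(Br)c(O)cc(O)c1C(=O)OCc1ccccc1 | intermediate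
15 | benzyl 3-bromo-5-[chloro(methoxy)methyl]-4,6-dihydroxy-2-methylbenzoate (racemic at the chloro ether carbon) | COC(Cl)c1c(O)c(Br)c(C)c(C(=O)OCc2ccccc2)c1O | intermediate (not isolated)
16 | benzyl 3-bromo-5-formyl-4,6-dihydroxy-2-methylbenzoate | Cc1c(Br)c(O)c(C=O)c(O)c1C(=O)OCc1ccccc1 | intermediate
17 | benzyl 4,6-bis(benzyloxy)-3-bromo-5-formyl-2-methylbenzoate | Cc1c(Br)c(OCc2ccccc2)c(C=O)c(OCc2ccccc2)c1C(=O)OCc1ccccc1 | intermediate
18 | benzyl 4,6-bis(benzyloxy)-5-formyl-2-methyl-3-(4,4,5,5-tetramethyl-1,3,2-dioxaborolan-2-yl)benzoate | Cc1c(B2OC(C)(C)C(C)(C)O2)c(OCc2ccccc2)c(C=O)c(OCc2ccccc2)c1C(=O)OCc1ccccc1 | intermediate (not isolated)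
19 | benzyl 2,4-bis(benzyloxy)-3-formyl-5-hydroxy-6-methylbenzoate | Cc1c(O)c(OCc2ccccc2)c(C=O)c(OCc2ccccc2)c1C(=O)OCc1ccccc1 | intermediate
20 | 4-methoxy-6-methyl-2-{[(trifluoromethyl)sulfonyl]oxy}-3-(trimethylsilyl)benzoyl chloride | COc1cc(C)c(C(=O)Cl)c(OS(=O)(=O)C(F)(F)F)c1[Si](C)(C)C | intermediate (not isolated)
21 | benzyl 2,4-bis(benzyloxy)-3-formyl-6-methyl-5-{[4-methoxy-6-methyl-2-(trifluoromethylsulfonyloxy)-3-(trimethylsilyl)benzoyl]oxy}benzoate | COc1cc(C)c(C(=O)Oc2c(C)c(C(=O)OCc3ccccc3)c(OCc3ccccc3)c(C=O)c2OCc2ccccc2)c(OS(=O)(=O)C(F)(F)F)c1[Si](C)(C)C | intermediate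
22 | N,N-dimethylformamide | CN(C)C=O | starting material
23 | C2–C3 aryne of the depside (benzyl 2,4-bis(benzyloxy)-3-formyl-5-[(4-methoxy-6-methyl-2,3-didehydrobenzoyl)oxy]-6-methylbenzoate) | COC1=CC(C)=C(C(=O)Oc2c(C)c(C(=O)OCc3ccccc3)c(OCc3ccccc3)c(C=O)c2OCc2ccccc2)C#C1 | intermediate (not isolated)
24 | benzyl 2,4-bis(benzyloxy)-5-{[2-(dimethylamino)-3-methoxy-5-methyl-2H-benzo[b]oxete-6-carbonyl]oxy}-3-formyl-6-methylbenzoate (racemic at the aminal carbon) | COc1cc(C)c(C(=O)Oc3c(C)c(C(=O)OCc4ccccc4)c(OCc4ccccc4)c(C=O)c3OCc3ccccc3)c2OC(N(C)C)c12 | intermediate (not isolated)
25 | benzyl 2,4-bis(benzyloxy)-5-({5-[(dimethylamino)methylidene]-4-methoxy-2-methyl-6-oxocyclohexa-1,3-diene-1-carbonyl}oxy)-3-formyl-6-methylbenzoate (alkene geometry not defined) | COC1=CC(C)=C(C(=O)Oc2c(C)c(C(=O)OCc3ccccc3)c(OCc3ccccc3)c(C=O)c2OCc2ccccc2)C(=O)C1=CN(C)C | intermediate (not isolated)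
26 | benzyl 2,4-bis(benzyloxy)-3-formyl-5-[(3-formyl-2-hydroxy-4-methoxy-6-methylbenzoyl)oxy]-6-methylbenzoate | COc1cc(C)c(C(=O)Oc2c(C)c(C(=O)OCc3ccccc3)c(OCc3ccccc3)c(C=O)c2OCc2ccccc2)c(O)c1C=O | intermediate
27 | 3-formyl-5-[(3-formyl-2-hydroxy-4-methoxy-6-methylbenzoyl)oxy]-2,4-dihydroxy-6-methylbenzoic acid | COc1cc(C)c(C(=O)Oc2c(C)c(C(=O)O)c(O)c(C=O)c2O)c(O)c1C=O | target

## Step count and least certain steps

Total step count: 12 (10 before the key step, 1 after it). Longest linear sequence: 8 steps (steps 5–9, 10, 11, 12); the ring A branch (steps 1–4, 10, 11, 12) has 7.

**Step 11 (key step).**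
- What may go wrong: erosion or reversal of the regioselectivity of addition across C2–C3, because attack at C2 takes place beside the bulky C1 ester, whose own inductive pull opposes that of the methoxyl. The aryne may also be consumed by the phenoxide that is being formed or by the quinone methide, and fluoride or phenoxide may transesterify the depside link.
- Fallback, setting out from 8 and 19 and returning at 26: 8 is decarbamoylated as in step 3 without the triflating agent and 9 is isolated. Rieche formylation of 9 (Cl2CHOMe, TiCl4, CH2Cl2, 0 °C) should put the formyl group on C3 by ipso-substitution of the silyl group, assisted by the ortho titanium phenoxide, to give allyl 3-formyl-2-hydroxy-4-methoxy-6-methylbenzoate F1. Deallylation (Pd(PPh3)4, morpholine, THF) would give 3-formyl-2-hydroxy-4-methoxy-6-methylbenzoic acid F2. Condensation of F2 with 19 by trifluoroacetic anhydride in toluene, the classical depside esterification through the mixed anhydride with the chelated 2-hydroxyl left free, would deliver 26.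

**Step 2.**
- What may go wrong: in the one-flask sequence, leftover chlorotrimethylsilane may consume the second base, or incomplete first silylation may lead to carboxylation between the oxygens. The second deprotonation, at the C–H flanked by the carbamate and the methyl group, may be incomplete or compete with deprotonation of a Si–CH3 group. Anionic Fries migration of the carbamoyl group may set in if the temperature rises, and the aryllithium may add a second time to the new ester.
- Fallback, setting out from 2 and returning at 11 without a second lithiation: only the first half of step 2 is run (through 3, 4 and 5) and aqueous work-up gives 3-methoxy-5-methyl-2-(trimethylsilyl)phenyl N-isopropylcarbamate F3. Decarbamoylation (Et2NH, DBU, MeCN, 40 °C) gives 3-methoxy-5-methyl-2-(trimethylsilyl)phenol F4. Magnesium-mediated ortho-formylation (MgCl2, Et3N, paraformaldehyde, MeCN, reflux) can reach only the one free ortho position and should give 2-hydroxy-4-methoxy-6-methyl-3-(trimethylsilyl)benzaldehyde F5. Triflation (PhNTf2, K2CO3, DMF) gives 2-formyl-5-methoxy-3-methyl-6-(trimethylsilyl)phenyl trifluoromethanesulfonate F6. Pinnick oxidation (NaClO2, NaH2PO4, 2-methylbut-2-ene, t-BuOH–H2O) gives 11 directly, so steps 3 and 4 are bypassed.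

**Step 10.**
- What may go wrong: slow acyl transfer between two di-ortho-substituted partners, which gives hydrolysis of the acid chloride or attack of the phenoxide at the sulfonyl group time to compete.
- Fallback, setting out from 8 and 19 and returning at 21 with the order of esterification and triflation reversed: 9 is isolated (step 3 without the triflating agent) and deallylated (Pd(PPh3)4, morpholine) to 2-hydroxy-4-methoxy-6-methyl-3-(trimethylsilyl)benzoic acid F7. Carbodiimide condensation of this ortho-hydroxy acid with 19 (DCC, toluene–Et2O) should be easier because a hydroxyl is much smaller than a triflate and hydrogen-bonds to the activated carbonyl. It would give benzyl 2,4-bis(benzyloxy)-3-formyl-5-{[2-hydroxy-4-methoxy-6-methyl-3-(trimethylsilyl)benzoyl]oxy}-6-methylbenzoate F8. Triflation of F8 (Tf2O, pyridine, CH2Cl2, 0 °C) gives 21.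

**Step 9.**
- What may go wrong: sluggish oxidative addition or transmetalation at the bromide flanked by benzyloxy and methyl, leading to protodebromination, and Dakin-type loss of the formyl group during the oxidation.
- Fallback, setting out from 17 and returning at 19: the C–O bond is formed directly by reductive elimination, in a palladium-catalysed hydroxylation with boric acid as the hydroxide source (Pd(OAc)2, t-BuBrettPhos, Cs2CO3, B(OH)3, NMP, 80 °C). No boron intermediate and no peroxide are involved; this fallback makes no new compound (entry F0).

**Step 6.**
- What may go wrong: poor site selectivity (bromination at C3' between the hydroxyls) or over-bromination.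
- Fallback, setting out from 13 and returning at 16 with the order of the two substitutions reversed: Rieche formylation of 13 (Cl2CHOMe, TiCl4, CH2Cl2, −10 °C), in which chelation of titanium by the two phenoxides favours C3', should give benzyl 3-formyl-2,4-dihydroxy-6-methylbenzoate F9 after separation from any C5' isomer. NBS can then brominate only C5' and gives 16.

## Further compounds

F1 | step 11 | allyl 3-formyl-2-hydroxy-4-methoxy-6-methylbenzoate | COc1cc(C)c(C(=O)OCC=C)c(O)c1C=O
F2 | step 11 | 3-formyl-2-hydroxy-4-methoxy-6-methylbenzoic acid | COc1cc(C)c(C(=O)O)c(O)c1C=O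
F3 | step 2 | 3-methoxy-5-methyl-2-(trimethylsilyl)phenyl N-isopropylcarbamate | COc1cc(C)cc(OC(=O)NC(C)C)c1[Si](C)(C)C
F4 | step 2 | 3-methoxy-5-methyl-2-(trimethylsilyl)phenol | COc1cc(C)cc(O)c1[Si](C)(C)C
F5 | step 2 | 2-hydroxy-4-methoxy-6-methyl-3-(trimethylsilyl)benzaldehyde | COc1cc(C)c(C=O)c(O)c1[Si](C)(C)C
F6 | step 2 | 2-formyl-5-methoxy-3-methyl-6-(trimethylsilyl)phenyl trifluoromethanesulfonate | COc1cc(C)c(C=O)c(OS(=O)(=O)C(F)(F)F)c1[Si](C)(C)C
F7 | step 10 | 2-hydroxy-4-methoxy-6-methyl-3-(trimethylsilyl)benzoic acid | COc1cc(C)c(C(=O)O)c(O)c1[Si](C)(C)C
F8 | step 10 | benzyl 2,4-bis(benzyloxy)-3-formyl-5-{[2-hydroxy-4-methoxy-6-methyl-3-(trimethylsilyl)benzoyl]oxy}-6-methylbenzoate | COc1cc(C)c(C(=O)Oc2c(C)c(C(=O)OCc3ccccc3)c(OCc3ccccc3)c(C=O)c2OCc2ccccc2)c(O)c1[Si](C)(C)C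
F0 | step 9 | none | none
F9 | step 6 | benzyl 3-formyl-2,4-dihydroxy-6-methylbenzoate | Cc1cc(O)c(C=O)c(O)c1C(=O)OCc1ccccc1
A1 | alternative 1 | benzyl 2,4-bis(benzyloxy)-6-methyl-5-[(3,5,7-trioxooctanoyl)oxy]benzoate | CC(=O)CC(=O)CC(=O)CC(=O)Oc1c(C)c(C(=O)OCc2ccccc2)c(OCc2ccccc2)cc1OCc1ccccc1
A2 | alternative 1 | benzyl 2,4-bis(benzyloxy)-5-[(2,4-dihydroxy-6-methylbenzoyl)oxy]-6-methylbenzoate | Cc1cc(O)cc(O)c1C(=O)Oc1c(C)c(C(=O)OCc2ccccc2)c(OCc2ccccc2)cc1OCc1ccccc1
A3 | alternative 2 | 2-(benzyloxy)-3-iodo-6-methoxy-4-methylbenzaldehyde | COc1cc(C)c(I)c(OCc2ccccc2)c1C=O
A4 | alternative 2 | carbon monoxide | [C-]#[O+]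
A5 | alternative 2 | benzyl 2,4-bis(benzyloxy)-5-{[2-(benzyloxy)-3-formyl-4-methoxy-6-methylbenzoyl]oxy}-3-formyl-6-methylbenzoate | COc1cc(C)c(C(=O)Oc2c(C)c(C(=O)OCc3ccccc3)c(OCc3ccccc3)c(C=O)c2OCc2ccccc2)c(OCc2ccccc2)c1C=O
A6 | alternative 3 | 1,3-dimethoxy-1-(trimethylsilyloxy)buta-1,3-diene (alkene geometry not defined) | COC(=C)C=C(OC)O[Si](C)(C)C
A7 | alternative 3 | benzyl 2,4-bis(benzyloxy)-5-(but-2-ynoyloxy)-6-methylbenzoate | CC#CC(=O)Oc1c(C)c(C(=O)OCc2ccccc2)c(OCc2ccccc2)cc1OCc1ccccc1
A8 | alternative 3 | benzyl 2,4-bis(benzyloxy)-5-[(2-hydroxy-4-methoxy-6-methylbenzoyl)oxy]-6-methylbenzoate | COc1cc(C)c(C(=O)Oc2c(C)c(C(=O)OCc3ccccc3)c(OCc3ccccc3)cc2OCc2ccccc2)c(O)c1
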